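**Retrosynthetic overview**
1. The core is a cis-fused furo[3,4-c]furan (ring A: C1–O2–C3–C3a–C6a; ring B: C3a–C4–O5–C6–C6a). The last disconnection is the aryl pivalate that masks the phenol.
2. Key disconnection, one operation: the C4–aryl bond together with the C3–C3a bond. The enabling feature is that C3 is a CH2 between O2 and C3a (a formaldehyde carbon, supplied by a MOM ether on O2) and C4 is the O5-bound carbon next to C3a (the α-carbon of a ring B enol ether C3a=C4). Attack of C3a on the MOM-derived oxocarbenium closes ring A and moves the cation to C4, where an aryltrifluoroborate delivers the aryl group on the convex face.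
3. Ring B (a 2,3-dihydrofuran) comes from a lactol, made by ozonolysis of an allyl group. O2 (MOM) and O5 (free OH) are told apart by regioselective opening of a 1,3-dioxane formal.
4. C1 and C6a come from a D-proline anti-aldol reaction of vanillin pivalate with pent-4-enal. The aryl donor comes from a commercial boronate phenol by prenylation and KHF2.
5. Ring order: ring B first (steps 7–8), then ring A, with C3a and C4 set in the key step.

Key step: step 9

Remark: furo[3,4-c]furan numbering (C1, O2, C3, C3a, C4, O5, C6, C6a) is used throughout. The SMILES is read as (1S,3aS,4R,6aS): cis ring fusion, the 4-hydroxy-3-methoxyphenyl group endo at C1, the 3-methoxy-4-(prenyloxy)phenyl group exo at C4.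

**Step 1**
Reactants: 1 2-methoxy-4-(4,4,5,5-tetramethyl-1,3,2-dioxaborolan-2-yl)phenol
Product: 2 2-[3-methoxy-4-(3-methylbut-2-en-1-yloxy)phenyl]-4,4,5,5-tetramethyl-1,3,2-dioxaborolane
Conditions: prenyl bromide, K2CO3, acetone, 40 °C
Reagents that add atoms: prenyl bromide (1-bromo-3-methylbut-2-ene), CC(C)=CCBr
Why: Williamson ether synthesis, in which the phenoxide attacks the primary allylic bromide by SN2 at oxygen and the pinacol boronate tolerates the carbonate base.

**Step 2**
Reactants: 2 2-[3-methoxy-4-(3-methylbut-2-en-1-yloxy)phenyl]-4,4,5,5-tetramethyl-1,3,2-dioxaborolane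
Product: 3 potassium trifluoro[3-methoxy-4-(3-methylbut-2-en-1-yloxy)phenyl]borate
Conditions: KHF2, MeOH–H2O, rt
Reagents that add atoms: potassium hydrogen difluoride (KHF2), F.[F-].[K+]
Why: Ligand exchange at boron (pinacol boronate to trifluoroborate) should give a bench-stable aryl donor whose C–B carbon lies para to the prenyloxy group, which fixes the site of the later aryl transfer.

**Step 3**
Reactants: 4 vanillin
Product: 5 4-formyl-2-methoxyphenyl pivalate
Conditions: PivCl, Et3N, DMAP (cat.), CH2Cl2, 0 °C → rt
Reagents that add atoms: pivaloyl chloride, CC(C)(C)C(=O)Cl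
Why: O-acylation by nucleophilic acyl substitution; the hindered ester resists aminolysis and borohydride, makes the aldehyde a better aldol acceptor and later keeps the C1 aryl group too electron-poor for benzylic ionisation.

**Step 4**
Reactants: 5 4-formyl-2-methoxyphenyl pivalate; 6 pent-4-enal
Product: 8 4-[(1S,2S)-1-hydroxy-2-(hydroxymethyl)pent-4-en-1-yl]-2-methoxyphenyl pivalate, via aldol aldehyde 7 (not isolated)
Conditions: D-proline (20 mol%), DMF, 4 °C, 6 added slowly; then MeOH, NaBH4, 0 °C
Reagents that add atoms: none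
Why: Proline-catalysed direct cross-aldol reaction (enamine catalysis), in which the (E)-enamine of 6 should add to the Si face of the aryl aldehyde through the acid-bridged chair-like transition state to set C1 (S) and C6a in the anti relationship, and the in situ reduction protects the adduct from retro-aldol cleavage and epimerisation.

**Step 5**
Reactants: 8 4-[(1S,2S)-1-hydroxy-2-(hydroxymethyl)pent-4-en-1-yl]-2-methoxyphenyl pivalate
Product: 9 2-methoxy-4-[(4S,5S)-5-(prop-2-en-1-yl)-1,3-dioxan-4-yl]phenyl pivalate
Conditions: CH2(OMe)2, CSA (cat.), CH2Cl2, reflux over 4 Å molecular sieves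
Reagents that add atoms: dimethoxymethane, COCOC
Why: Acid-catalysed transacetalisation should tie the anti-1,3-diol into the trans-diequatorial 1,3-dioxane and place the future C3 between O2 and O5 without touching a stereocentre.

**Step 6**
Reactants: 9 2-methoxy-4-[(4S,5S)-5-(prop-2-en-1-yl)-1,3-dioxan-4-yl]phenyl pivalate
Product: 12 4-[(1S,2S)-2-(hydroxymethyl)-1-(methoxymethoxy)pent-4-en-1-yl]-2-methoxyphenyl pivalate, via pyridinium salt 10 (not isolated), via silyl ether 11 (not isolated)
Conditions: TMSOTf, 2,2′-bipyridyl, CH2Cl2, 0 °C; then MeOH, rt; aqueous citric acid work-up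
Reagents that add atoms: methanol, CO
Why: Regiocontrolled cleavage of a methylene acetal by silyl triflate–2,2′-bipyridyl, in which the silyl group goes to the less hindered primary oxygen and the CH2 stays on the benzylic oxygen as an N-(alkoxymethyl)pyridinium ion that methanol converts into the MOM ether, so that O2 carries C3 and O5 is set free.

**Step 7**
Reactants: 12 4-[(1S,2S)-2-(hydroxymethyl)-1-(methoxymethoxy)pent-4-en-1-yl]-2-methoxyphenyl pivalate
Product: 15 4-[(S)-[(3S)-5-hydroxyoxolan-3-yl](methoxymethoxy)methyl]-2-methoxyphenyl pivalate (both anomers), via ozonide 13 (not isolated), via hydroxy aldehyde 14 (not isolated)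
Conditions: O3 (until the alkene is consumed), CH2Cl2, −78 °C; then PPh3, −78 °C → rt
Reagents that add atoms: ozone, [O-][O+]=O
Why: Ozonolysis (Criegee mechanism) with reductive work-up should cleave the terminal alkene, far more reactive than the acylated arene, to the C4 aldehyde, which closes on the only free hydroxyl (O5) to the five-membered lactol of ring B.

**Step 8**
Reactants: 15 4-[(S)-[(3S)-5-hydroxyoxolan-3-yl](methoxymethoxy)methyl]-2-methoxyphenyl pivalate
Product: 17 4-[(S)-[(3S)-2,3-dihydrofuran-3-yl](methoxymethoxy)methyl]-2-methoxyphenyl pivalate, via anomeric mesylate 16 (not isolated)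
Conditions: MsCl, Et3N (excess), CH2Cl2, −40 °C → 40 °C; chromatography on Et3N-deactivated silica
Reagents that add atoms: none
Why: Lactol dehydration by sulfonylation–elimination (the furanoid glycal synthesis), in which the anomeric mesylate ionises and loses a C3a proton to the amine to give the C3a=C4 enol ether while the MOM ether, the pivalate and C6a stay untouched.

**Step 9**
Reactants: 17 4-[(S)-[(3S)-2,3-dihydrofuran-3-yl](methoxymethoxy)methyl]-2-methoxyphenyl pivalate; 3 potassium trifluoro[3-methoxy-4-(3-methylbut-2-en-1-yloxy)phenyl]borate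
Product: 21 2-methoxy-4-[(1S,3aS,4R,6aS)-4-[3-methoxy-4-(3-methylbut-2-en-1-yloxy)phenyl]tetrahydro-1H,3H-furo[3,4-c]furan-1-yl]phenyl pivalate, via oxocarbenium ion 18 (not isolated), via bicyclic oxocarbenium ion 19 (not isolated), via bicyclic methyl acetal 20 (not isolated)
Conditions: TMSOTf (10 mol%), 2,6-di-tert-butyl-4-methylpyridine (20 mol%), CH2Cl2 (0.01 M), −78 → −30 °C; then 3, BF3·OEt2, MeCN, −40 → 0 °C; aqueous NaHCO3
Reagents that add atoms: none
Why: Proposed new method: the silyl triflate should ionise the MOM acetal at its methoxy end to the formaldehyde-type oxocarbenium ion 18, the nucleophilic C3a of the ring B enol ether attacks its CH2 carbon to close ring A and shift the cation to C4 (19), which rests as methyl acetal 20 until BF3·OEt2 re-ionises it and turns 3 into the aryl(difluoro)borane that transfers its aryl group ipso to C4. The closest known reactions are the Lewis-acid acetal–enol ether condensation in its ring-forming vinyl-acetal (Petasis–Ferrier type) variants and the BF3-promoted substitution of acetals by potassium organotrifluoroborates, merged here into one Prins-type cyclisation/C-arylation cascade. Ring A closes in the 5-endo-trig mode at the oxocarbenium carbon (O2 and C3 both inside the new ring) with the enol ether exo, the mode that operates in those vinyl-acetal rearrangements. C3a is fixed by the tether, because the side chain on C6a can only reach the face of ring B on which it stands, so the ring fusion is cis; C4 is set by attack of the aryl donor on the convex face of the cis-fused bicycle, the concave face being blocked by ring A and its endo aryl group at C1, and the exo aryl ether is also the thermodynamic epimer should the benzylic C4–O5 bond re-ionise. The step needs ionisation of the MOM group without protonation or oligomerisation of the enol ether (aprotic silyl triflate, hindered pyridine, dilution, low temperature), no interception of 18 by the aryl donor (3 is added only after ring closure), aryl transfer at the boron-bearing carbon only (ipso substitution para to the prenyloxy group) and no ionisation at C1 (the pivalate makes that aryl group electron-poor).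

**Step 10**
Reactants: 21 2-methoxy-4-[(1S,3aS,4R,6aS)-4-[3-methoxy-4-(3-methylbut-2-en-1-yloxy)phenyl]tetrahydro-1H,3H-furo[3,4-c]furan-1-yl]phenyl pivalate
Product: 22 4-[(1S,3aS,4R,6aS)-4-[3-methoxy-4-(3-methylbut-2-en-1-yloxy)phenyl]tetrahydro-1H,3H-furo[3,4-c]furan-1-yl]-2-methoxyphenol (target)
Conditions: NaOMe, MeOH, 0 °C → rt; aqueous NH4Cl
Reagents that add atoms: none
Why: Transesterification (methanolysis) of the aryl pivalate, whose phenoxide is a good leaving group, should free the phenol under basic conditions that leave the prenyl ether, the benzylic ethers and all four stereocentres untouched.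

**Compound list**
1 | 2-methoxy-4-(4,4,5,5-tetramethyl-1,3,2-dioxaborolan-2-yl)phenol | COc1cc(B2OC(C)(C)C(C)(C)O2)ccc1O | starting material
2 | 2-[3-methoxy-4-(3-methylbut-2-en-1-yloxy)phenyl]-4,4,5,5-tetramethyl-1,3,2-dioxaborolane | COc1cc(B2OC(C)(C)C(C)(C)O2)ccc1OCC=C(C)C | intermediate
3 | potassium trifluoro[3-methoxy-4-(3-methylbut-2-en-1-yloxy)phenyl]borate | COc1cc([B-](F)(F)F)ccc1OCC=C(C)C.[K+] | intermediate
4 | vanillin (4-hydroxy-3-methoxybenzaldehyde) | COc1cc(C=O)ccc1O | starting material
5 | 4-formyl-2-methoxyphenyl pivalate | COc1cc(C=O)ccc1OC(=O)C(C)(C)C | intermediate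
6 | pent-4-enal | C=CCCC=O | starting material
7 | 4-[(1S,2R)-2-formyl-1-hydroxypent-4-en-1-yl]-2-methoxyphenyl pivalate (anti-aldol aldehyde) | COc1cc([C@@H](O)[C@H](C=O)CC=C)ccc1OC(=O)C(C)(C)C | intermediate (not isolated)
8 | 4-[(1S,2S)-1-hydroxy-2-(hydroxymethyl)pent-4-en-1-yl]-2-methoxyphenyl pivalate | COc1cc([C@@H](O)[C@H](CO)CC=C)ccc1OC(=O)C(C)(C)C | intermediate
9 | 2-methoxy-4-[(4S,5S)-5-(prop-2-en-1-yl)-1,3-dioxan-4-yl]phenyl pivalate | COc1cc([C@H]2OCOC[C@@H]2CC=C)ccc1OC(=O)C(C)(C)C | intermediate
10 | 1-[({(1S,2S)-1-[3-methoxy-4-(pivaloyloxy)phenyl]-2-[(trimethylsilyloxy)methyl]pent-4-en-1-yl}oxy)methyl]-2-(pyridin-2-yl)pyridinium triflate | COc1cc([C@@H](OC[n+]2ccccc2-c2ccccn2)[C@H](CO[Si](C)(C)C)CC=C)ccc1OC(=O)C(C)(C)C.[O-]S(=O)(=O)C(F)(F)F | intermediate (not isolated)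
11 | 2-methoxy-4-[(1S,2S)-1-(methoxymethoxy)-2-[(trimethylsilyloxy)methyl]pent-4-en-1-yl]phenyl pivalate | COc1cc([C@@H](OCOC)[C@H](CO[Si](C)(C)C)CC=C)ccc1OC(=O)C(C)(C)C | intermediate (not isolated)
12 | 4-[(1S,2S)-2-(hydroxymethyl)-1-(methoxymethoxy)pent-4-en-1-yl]-2-methoxyphenyl pivalate | COc1cc([C@@H](OCOC)[C@H](CO)CC=C)ccc1OC(=O)C(C)(C)C | intermediate
13 | 4-[(1S,2S)-2-(hydroxymethyl)-1-(methoxymethoxy)-3-(1,2,4-trioxolan-3-yl)propyl]-2-methoxyphenyl pivalate (ozonide) | COc1cc([C@@H](OCOC)[C@H](CO)CC2OCOO2)ccc1OC(=O)C(C)(C)C | intermediate (not isolated)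
14 | 4-[(1S,2S)-2-(hydroxymethyl)-1-(methoxymethoxy)-4-oxobutyl]-2-methoxyphenyl pivalate | COc1cc([C@@H](OCOC)[C@H](CO)CC=O)ccc1OC(=O)C(C)(C)C | intermediate (not isolated)
15 | 4-[(S)-[(3S)-5-hydroxyoxolan-3-yl](methoxymethoxy)methyl]-2-methoxyphenyl pivalate (both anomers) | COc1cc([C@@H](OCOC)[C@@H]2COC(O)C2)ccc1OC(=O)C(C)(C)C | intermediate
16 | 4-[(S)-[(3S)-5-(methylsulfonyloxy)oxolan-3-yl](methoxymethoxy)methyl]-2-methoxyphenyl pivalate | COc1cc([C@@H](OCOC)[C@@H]2COC(OS(C)(=O)=O)C2)ccc1OC(=O)C(C)(C)C | intermediate (not isolated)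
17 | 4-[(S)-[(3S)-2,3-dihydrofuran-3-yl](methoxymethoxy)methyl]-2-methoxyphenyl pivalate | COc1cc([C@@H](OCOC)[C@@H]2COC=C2)ccc1OC(=O)C(C)(C)C | intermediate
18 | {(S)-[(3S)-2,3-dihydrofuran-3-yl][3-methoxy-4-(pivaloyloxy)phenyl]methyl}(methylidene)oxonium triflate | COc1cc([C@@H]([O+]=C)[C@@H]2COC=C2)ccc1OC(=O)C(C)(C)C.[O-]S(=O)(=O)C(F)(F)F | intermediate (not isolated)
19 | cis-fused bicyclic oxocarbenium triflate (O5=C4 cation of the (1S,3aS,6aS)-1-aryl-furo[3,4-c]furan) | COc1cc([C@H]2OC[C@@H]3[C@H]2C[O+]=C3)ccc1OC(=O)C(C)(C)C.[O-]S(=O)(=O)C(F)(F)F | intermediate (not isolated)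
20 | 2-methoxy-4-[(1S,3aS,6aS)-4-methoxytetrahydro-1H,3H-furo[3,4-c]furan-1-yl]phenyl pivalate (C4 epimers) | COc1cc([C@H]2OC[C@@H]3[C@H]2COC3OC)ccc1OC(=O)C(C)(C)C | intermediate (not isolated)
21 | 2-methoxy-4-[(1S,3aS,4R,6aS)-4-[3-methoxy-4-(3-methylbut-2-en-1-yloxy)phenyl]tetrahydro-1H,3H-furo[3,4-c]furan-1-yl]phenyl pivalate | COc1cc([C@H]2OC[C@@H]3[C@H]2CO[C@H]3c2ccc(OCC=C(C)C)c(OC)c2)ccc1OC(=O)C(C)(C)C | intermediate
22 | 4-[(1S,3aS,4R,6aS)-4-[3-methoxy-4-(3-methylbut-2-en-1-yloxy)phenyl]tetrahydro-1H,3H-furo[3,4-c]furan-1-yl]-2-methoxyphenol | COc1cc([C@H]2OC[C@@H]3[C@H]2CO[C@H]3c2ccc(OCC=C(C)C)c(OC)c2)ccc1O | target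

**Step count**
Total: 10 steps. Longest linear sequence: 8 steps (4 → 22, steps 3 to 10).

**Steps most likely to fail**

1. Step 9. The enol ether may oligomerise or be protonated faster than it closes onto the formaldehyde-derived cation, and aryl transfer may be too slow at the temperatures at which the prenyl ether survives the boron Lewis acid. The fallback sets out from 17 and comes back at 21; it separates ring closure from arylation and makes the aryl–C4 bond by carbonyl addition. Catalytic TMSOTf alone closes ring A (an intramolecular acetal–enol ether condensation) and 20 is now isolated. Aqueous acetic acid in THF hydrolyses 20 to the bicyclic lactol F1. Commercial 4-bromo-2-methoxyphenol is prenylated (prenyl bromide, K2CO3) to the aryl bromide F2, which with Mg in THF gives the aryl Grignard reagent F3. Addition of F3 to the open hydroxy-aldehyde form of F1 at −40 °C, where the hindered pivalate should be spared, gives the benzylic diol F4 as a mixture at the new carbinol carbon. Catalytic CSA in CH2Cl2 then ionises only the 4-alkoxybenzylic carbinol, and the primary alcohol on C6 closes ring B. Either carbinol epimer should converge on the exo aryl ether 21, because closure on the convex side is both the kinetic and the thermodynamic outcome when the C1 aryl group is endo and, as its pivalate, not ionisable.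

2. Step 4. Anti/syn control with an aromatic acceptor may be modest, and self-aldolisation of the donor aldehyde may consume material. The fallback sets out from 5 and comes back at 8; it replaces catalyst control by auxiliary control. (S)-4-Benzyl-1,3-oxazolidin-2-one is acylated with pent-4-enoyl chloride (nBuLi, THF, −78 °C) to the imide F5. The MgCl2-catalysed anti-aldol reaction of F5 with 5 (MgCl2, Et3N, TMSCl, EtOAc, rt; then TFA/MeOH) should give the anti-aldol imide F6, the chelated (Z)-enolate being attacked on the face away from the benzyl group as in alkylations of such imides. NaBH4 in THF–H2O then removes the auxiliary reductively and returns diol 8.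

3. Step 8. The anomeric sulfonate or chloride may persist or revert to the lactol, and the acid-sensitive enol ether may hydrate or oligomerise during isolation. The fallback sets out from 15 and comes back at 17; it replaces ionisation by a thermal syn-elimination under neutral conditions. PhSSPh and PBu3 convert 15 into the phenylthio acetal F7. mCPBA at −78 °C oxidises it to the sulfoxide F8. Heating F8 in toluene with Et3N expels benzenesulfenic acid by sulfoxide syn-elimination toward C3a and gives 17.

**Further compounds**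
F1 | step 9 | bicyclic lactol: 2-methoxy-4-[(1S,3aS,6aS)-4-hydroxytetrahydro-1H,3H-furo[3,4-c]furan-1-yl]phenyl pivalate | COc1cc([C@H]2OC[C@@H]3[C@H]2COC3O)ccc1OC(=O)C(C)(C)C
F2 | step 9 | aryl bromide: 4-bromo-2-methoxy-1-(3-methylbut-2-en-1-yloxy)benzene | COc1cc(Br)ccc1OCC=C(C)C
F3 | step 9 | aryl Grignard reagent: [3-methoxy-4-(3-methylbut-2-en-1-yloxy)phenyl]magnesium bromide | COc1cc([Mg]Br)ccc1OCC=C(C)C
F4 | step 9 | benzylic diol: 2-methoxy-4-[(2S,3S,4S)-3-(hydroxymethyl)-4-{hydroxy[3-methoxy-4-(3-methylbut-2-en-1-yloxy)phenyl]methyl}oxolan-2-yl]phenyl pivalate (carbinol epimers) | COc1cc([C@H]2OC[C@@H](C(O)c3ccc(OCC=C(C)C)c(OC)c3)[C@H]2CO)ccc1OC(=O)C(C)(C)C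
F5 | step 4 | imide: (4S)-4-benzyl-3-(pent-4-enoyl)-1,3-oxazolidin-2-one | C=CCCC(=O)N1[C@@H](Cc2ccccc2)COC1=O
F6 | step 4 | anti-aldol imide: 2-methoxy-4-[(1S,2R)-2-{[(4S)-4-benzyl-2-oxo-1,3-oxazolidin-3-yl]carbonyl}-1-hydroxypent-4-en-1-yl]phenyl pivalate | COc1cc([C@@H](O)[C@@H](CC=C)C(=O)N2[C@@H](Cc3ccccc3)COC2=O)ccc1OC(=O)C(C)(C)C
F7 | step 8 | phenylthio acetal: 2-methoxy-4-[(S)-(methoxymethoxy)[(3S)-5-(phenylsulfanyl)oxolan-3-yl]methyl]phenyl pivalate | COc1cc([C@@H](OCOC)[C@@H]2COC(Sc3ccccc3)C2)ccc1OC(=O)C(C)(C)C
F8 | step 8 | sulfoxide: 2-methoxy-4-[(S)-(methoxymethoxy)[(3S)-5-(phenylsulfinyl)oxolan-3-yl]methyl]phenyl pivalate | COc1cc([C@@H](OCOC)[C@@H]2COC(S(=O)c3ccccc3)C2)ccc1OC(=O)C(C)(C)C
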